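Ring numbering: C1 is the stereocentre, then C2, C3=C4(CH2OH), C5, C6, C7=C8(Me), C9, C10, C11=C12(Me), C13, C14. The route rests on the C10–C11 bond, which joins the homoallylic arm of the E olefin C7=C8 to the CH of the only Z ring olefin. The precursor is an acyclic ester in which C10 is the terminus of a 1,3-diene (C7=C8–C9=C10) and C11 a Z-iodoalkene. Hydroboration reverses the polarity of C10, and an intramolecular B-alkyl Suzuki–Miyaura coupling closes the 14-membered ring in the same operation, with retention of the Z geometry. C1 stems from a Johnson–Claisen chirality transfer.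

Key step: step 11

Remark: the target is read as R at C1, with Z geometry at C3=C4 (CH2OH cis to C2) and at C11=C12, and E geometry at C7=C8 and in the side-chain C(Me)=CH olefin. Compounds 1, 2, 14 and 17 and all reagents named are taken as commercial.

Step 1
Reactants: 1 5-bromo-2-methylpent-2-ene; 2 propyne
Product: 5 (1Z)-1-iodo-2,6-dimethylhepta-1,5-diene, via Grignard reagent 3 (not isolated), via alkenylcopper 4 (not isolated)
Conditions: Mg, Et2O, reflux; CuBr·SMe2 (1 equiv), Et2O/Me2S, −45 °C; 2 (excess), −25 °C; I2, THF, −50 → 0 °C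
Reagents that add atoms: iodine, [I][I]
Why: Normant carbocupration, in which the alkylcopper should add syn across propyne with copper on the terminal carbon, so that the new chain and copper are cis and iodinolysis with retention fixes the Z-iodoalkene that later becomes C11=C12.

Step 2
Reactants: 5 (1Z)-1-iodo-2,6-dimethylhepta-1,5-diene
Product: 7 (2E,6Z)-7-iodo-2,6-dimethylhepta-2,6-dienal, via allylic alcohol 6 (not isolated)
Conditions: SeO2 (cat.), t-BuOOH, salicylic acid (cat.), CH2Cl2, rt; crude mixture, MnO2, CH2Cl2, rt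
Reagents that add atoms: selenium dioxide, O=[Se]=O; tert-butyl hydroperoxide, CC(C)(C)OO
Why: Riley allylic oxidation (ene reaction then [2,3]-sigmatropic shift) should attack the E-methyl group of the electron-rich gem-dimethyl olefin and not the iodine-deactivated olefin, and MnO2 should then take the allylic alcohol on to the E-enal.

Step 3
Reactants: 7 (2E,6Z)-7-iodo-2,6-dimethylhepta-2,6-dienal
Product: 9 (4R,5E,9Z)-10-iodo-5,9-dimethyldeca-1,5,9-trien-4-ol, via borinate ester 8 (not isolated)
Conditions: (+)-Ipc2BOMe [from (−)-α-pinene], allylMgBr, Et2O, 0 °C → rt; 7, −78 °C; NaOH, H2O2, rt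
Reagents that add atoms: allylmagnesium bromide, C=CC[Mg]Br
Why: Brown asymmetric allylboration through a closed chair transition state, in which the isopinocampheyl groups derived from (−)-α-pinene should steer the allyl group to the Re face of the enal and so set the R carbinol centre.

Step 4
Reactants: 9 (4R,5E,9Z)-10-iodo-5,9-dimethyldeca-1,5,9-trien-4-ol
Product: 10 (5R,6E,10Z)-11-iodo-2,6,10-trimethylundeca-2,6,10-trien-5-ol
Conditions: 2-methylbut-2-ene (solvent), second-generation Grubbs catalyst RuCl2(H2IMes)(PCy3)(=CHPh) (3 mol %), 35 °C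
Reagents that add atoms: 2-methylbut-2-ene, CC=C(C)C
Why: Olefin cross-metathesis, in which only the monosubstituted terminal olefin should enter the catalytic cycle, so that the allyl group becomes a prenyl group while the trisubstituted olefins, the iodoalkene and the carbinol centre stay unchanged.

Step 5
Reactants: 10 (5R,6E,10Z)-11-iodo-2,6,10-trimethylundeca-2,6,10-trien-5-ol
Product: 12 ethyl (3R,4E)-3-[(3Z)-4-iodo-3-methylbut-3-en-1-yl]-4,8-dimethylnona-4,7-dienoate, via ketene acetal 11 (not isolated)
Conditions: MeC(OEt)3 (excess), EtCO2H (cat.), 140 °C, EtOH distilled off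
Reagents that add atoms: triethyl orthoacetate, CCOC(C)(OCC)OCC
Why: Johnson–Claisen rearrangement, in which the [3,3] shift through a chair transition state with the prenyl-bearing carbinol substituent equatorial should pass the R carbinol configuration suprafacially across the E olefin to the new C–C bond, setting C1 as R and the side-chain olefin as E in one event.

Step 6
Reactants: 12 ethyl (3R,4E)-3-[(3Z)-4-iodo-3-methylbut-3-en-1-yl]-4,8-dimethylnona-4,7-dienoate
Product: 13 (3R,4E)-3-[(3Z)-4-iodo-3-methylbut-3-en-1-yl]-4,8-dimethylnona-4,7-dienal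
Conditions: i-Bu2AlH (1.1 equiv), CH2Cl2, −78 °C; aq. potassium sodium tartrate
Reagents that add atoms: none
Why: Partial ester reduction, which should stop at the aldehyde because the tetrahedral aluminium hemiacetal is stable at −78 °C, and the stereocentre, being β to the carbonyl group, cannot epimerise.

Step 7
Reactants: 14 cyclopropyl methyl ketone
Product: 15 2-cyclopropylbut-3-en-2-ol (racemic)
Conditions: vinylMgBr, THF, 0 °C; then H2O
Reagents that add atoms: vinylmagnesium bromide, C=C[Mg]Br
Why: Grignard 1,2-addition to the ketone, whose new stereocentre is of no consequence because it is destroyed in the next step.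

Step 8
Reactants: 15 2-cyclopropylbut-3-en-2-ol
Product: 16 (3E)-6-bromo-3-methylhexa-1,3-diene
Conditions: 48% aq. HBr, 0 °C; chromatography on AgNO3-impregnated silica
Reagents that add atoms: hydrogen bromide, Br
Why: Julia cyclopropylcarbinyl-to-homoallyl rearrangement, in which ionisation gives an allyl-stabilised cyclopropylcarbinyl cation and bromide opens the strained ring at a CH2 group, which should give mainly the E-diene, while capture at the allylic terminus is reversible and any Z isomer is to be removed on the silver-loaded silica.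

Step 9
Reactants: 17 methyl bis(2,2,2-trifluoroethyl)phosphonoacetate; 16 (3E)-6-bromo-3-methylhexa-1,3-diene
Product: 18 methyl (5E)-2-[bis(2,2,2-trifluoroethoxy)phosphoryl]-6-methylocta-5,7-dienoate (racemic)
Conditions: 17 (excess), NaH, DMF, 0 °C; 16, n-Bu4NI (cat.), 50 °C
Reagents that add atoms: none
Why: SN2 alkylation of the sodium phosphonoacetate enolate with the primary bromide (iodide exchange in the flask), in which the stabilised, weakly basic anion should disfavour E2 elimination and the excess of 17 should limit double alkylation.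

Step 10
Reactants: 13 (3R,4E)-3-[(3Z)-4-iodo-3-methylbut-3-en-1-yl]-4,8-dimethylnona-4,7-dienal; 18 methyl (5E)-2-[bis(2,2,2-trifluoroethoxy)phosphoryl]-6-methylocta-5,7-dienoate
Product: 19 methyl (2Z,5R,6E)-5-[(3Z)-4-iodo-3-methylbut-3-en-1-yl]-6,10-dimethyl-2-[(3E)-4-methylhexa-3,5-dien-1-yl]undeca-2,6,9-trienoate
Conditions: 18, KN(SiMe3)2, 18-crown-6, THF, −78 °C; then 13
Reagents that add atoms: none
Why: Still–Gennari variant of the Horner–Wadsworth–Emmons olefination, in which the electron-poor trifluoroethyl phosphonate under dissociating conditions should eliminate from the kinetic adduct and place the aldehyde residue cis to the ester, giving the Z-enoate geometry needed at C3=C4.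

Step 11
Reactants: 19 methyl (2Z,5R,6E)-5-[(3Z)-4-iodo-3-methylbut-3-en-1-yl]-6,10-dimethyl-2-[(3E)-4-methylhexa-3,5-dien-1-yl]undeca-2,6,9-trienoate
Product: 21 methyl (1Z,4R,7Z,11E)-7,11-dimethyl-4-[(2E)-6-methylhepta-2,5-dien-2-yl]cyclotetradeca-1,7,11-triene-1-carboxylate, via alkylborane 20 (not isolated)
Conditions: 9-BBN (1.5 equiv), THF, 0 °C → rt; then slow addition to Pd(dppf)Cl2 (20 mol %), AsPh3 (20 mol %), Cs2CO3 (3 equiv), degassed DMF/THF/H2O, 50 °C, final concentration 2 mM
Reagents that add atoms: none
Why: 9-BBN should add anti-Markovnikov to the only monosubstituted olefin, the C9=C10 vinyl terminus of the 1,3-diene, so that C10 becomes a nucleophilic B-alkyl centre while the ester, the iodoalkene and all trisubstituted olefins are left alone; oxidative addition of zerovalent palladium into the C11–I bond, base-assisted transfer of the alkyl group from boron to divalent palladium and reductive elimination then form C10–C11. The closest known reaction type is the intramolecular B-alkyl Suzuki–Miyaura macrocyclisation of an iodoalkene with a 9-BBN alkylborane made in the flask. The 14-membered carbocycle is closed end to end by reductive elimination from a 15-membered alkyl(alkenyl)palladacycle under slow-addition high dilution. No new stereocentre is formed: the Z geometry of C11=C12 is carried over with retention from the Z-iodoalkene, and C1 is remote and untouched. The step needs regioselective hydroboration, secured by the bulk of 9-BBN and the terminal position of C10, and ring closure in preference to oligomerisation and β-hydride elimination, secured by slow addition, the dppf/AsPh3 ligand set and the three preformed olefins that limit the freedom of the chain.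

Step 12
Reactants: 21 methyl (1Z,4R,7Z,11E)-7,11-dimethyl-4-[(2E)-6-methylhepta-2,5-dien-2-yl]cyclotetradeca-1,7,11-triene-1-carboxylate
Product: 22 [(1Z,4R,7Z,11E)-7,11-dimethyl-4-[(2E)-6-methylhepta-2,5-dien-2-yl]cyclotetradeca-1,7,11-trien-1-yl]methanol
Conditions: i-Bu2AlH (2.5 equiv), CH2Cl2, −78 °C; aq. potassium sodium tartrate
Reagents that add atoms: none
Why: 1,2-Reduction of the conjugated methyl ester by the aluminium hydride should give the allylic alcohol without touching any olefin geometry or the stereocentre, and the product is the target.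

Compound list
1 | 5-bromo-2-methylpent-2-ene | CC(C)=CCCBr | starting material
2 | propyne | CC#C | starting material
3 | 4-methylpent-3-en-1-ylmagnesium bromide | CC(C)=CCC[Mg]Br | intermediate
4 | [(1Z)-2,6-dimethylhepta-1,5-dien-1-yl]copper | CC(C)=CCC/C(C)=C\[Cu] | intermediate
5 | (1Z)-1-iodo-2,6-dimethylhepta-1,5-diene | CC(C)=CCC/C(C)=C\I | intermediate
6 | (2E,6Z)-7-iodo-2,6-dimethylhepta-2,6-dien-1-ol | OC/C(C)=C/CC/C(C)=C\I | intermediate
7 | (2E,6Z)-7-iodo-2,6-dimethylhepta-2,6-dienal | O=C/C(C)=C/CC/C(C)=C\I | intermediate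
8 | bis(isopinocampheyl)borinate of 9, Ipc groups from (−)-α-pinene | C=CC[C@@H](OB([C@H]1C[C@H]2C[C@@H]([C@@H]1C)C2(C)C)[C@H]1C[C@H]2C[C@@H]([C@@H]1C)C2(C)C)/C(C)=C/CC/C(C)=C\I | intermediate
9 | (4R,5E,9Z)-10-iodo-5,9-dimethyldeca-1,5,9-trien-4-ol | C=CC[C@@H](O)/C(C)=C/CC/C(C)=C\I | intermediate
10 | (5R,6E,10Z)-11-iodo-2,6,10-trimethylundeca-2,6,10-trien-5-ol | CC(C)=CC[C@@H](O)/C(C)=C/CC/C(C)=C\I | intermediate
11 | 1-ethoxyvinyl ether (ketene acetal) of 10 | C=C(OCC)O[C@H](CC=C(C)C)/C(C)=C/CC/C(C)=C\I | intermediate
12 | ethyl (3R,4E)-3-[(3Z)-4-iodo-3-methylbut-3-en-1-yl]-4,8-dimethylnona-4,7-dienoate | CCOC(=O)C[C@@H](CC/C(C)=C\I)/C(C)=C/CC=C(C)C | intermediate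
13 | (3R,4E)-3-[(3Z)-4-iodo-3-methylbut-3-en-1-yl]-4,8-dimethylnona-4,7-dienal | O=CC[C@@H](CC/C(C)=C\I)/C(C)=C/CC=C(C)C | intermediate
14 | cyclopropyl methyl ketone | CC(=O)C1CC1 | starting material
15 | 2-cyclopropylbut-3-en-2-ol (racemic) | CC(O)(C=C)C1CC1 | intermediate
16 | (3E)-6-bromo-3-methylhexa-1,3-diene | BrCC/C=C(\C)C=C | intermediate
17 | methyl bis(2,2,2-trifluoroethyl)phosphonoacetate | COC(=O)CP(=O)(OCC(F)(F)F)OCC(F)(F)F | starting material
18 | methyl (5E)-2-[bis(2,2,2-trifluoroethoxy)phosphoryl]-6-methylocta-5,7-dienoate (racemic) | COC(=O)C(CC/C=C(\C)C=C)P(=O)(OCC(F)(F)F)OCC(F)(F)F | intermediate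
19 | methyl (2Z,5R,6E)-5-[(3Z)-4-iodo-3-methylbut-3-en-1-yl]-6,10-dimethyl-2-[(3E)-4-methylhexa-3,5-dien-1-yl]undeca-2,6,9-trienoate | COC(=O)/C(CC/C=C(\C)C=C)=C\C[C@@H](CC/C(C)=C\I)/C(C)=C/CC=C(C)C | intermediate
20 | methyl (2Z,5R,6E)-2-[(3E)-6-(9-borabicyclo[3.3.1]nonan-9-yl)-4-methylhex-3-en-1-yl]-5-[(3Z)-4-iodo-3-methylbut-3-en-1-yl]-6,10-dimethylundeca-2,6,9-trienoate | COC(=O)/C(CC/C=C(\C)CCB1C2CCCC1CCC2)=C\C[C@@H](CC/C(C)=C\I)/C(C)=C/CC=C(C)C | intermediate
21 | methyl (1Z,4R,7Z,11E)-7,11-dimethyl-4-[(2E)-6-methylhepta-2,5-dien-2-yl]cyclotetradeca-1,7,11-triene-1-carboxylate | COC(=O)/C1=C\C[C@H](/C(C)=C/CC=C(C)C)CC/C(C)=C\CC/C(C)=C/CC1 | intermediate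
22 | [(1Z,4R,7Z,11E)-7,11-dimethyl-4-[(2E)-6-methylhepta-2,5-dien-2-yl]cyclotetradeca-1,7,11-trien-1-yl]methanol | OC/C1=C\C[C@H](/C(C)=C/CC=C(C)C)CC/C(C)=C\CC/C(C)=C/CC1 | target

Total step count: 12. Longest linear sequence: 9 steps (steps 1 to 6, then 10, 11 and 12); steps 7 to 9 build the second fragment.

Steps most likely to fail

Step 11. Intermolecular coupling to oligomers, β-hydride elimination from the alkylpalladium intermediate or protodeboronation may outrun ring closure, and hydroboration of the conjugated diene may be incomplete. The fallback sets out from 19 and comes back at 21; it forms the same C10–C11 bond by a Negishi ring closure that needs neither base nor water and starts from an isolated C10 electrophile. Hydroboration of 19 with 9-BBN followed by NaBO3·4H2O should give the C10 primary alcohol F1. I2, PPh3 and imidazole turn it into the primary iodide F2. Activated zinc dust (THF, 40 °C) should insert into the alkyl C–I bond only and give the alkylzinc iodide F3, which is added slowly to Pd(PPh3)4 in THF at 60 °C to give 21.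

Step 8. Ring opening of the cyclopropylcarbinyl cation may proceed with poor E/Z control, and capture of the cation at its allylic terminus may divert material. The fallback sets out from 17 and comes back at 18; it fixes the C7=C8 geometry by a syn hydrometalation instead of a cation rearrangement. Commercial pent-3-yn-1-ol is hydrozirconated with Cp2Zr(H)Cl (excess, THF) and iodinated to (3E)-4-iodopent-3-en-1-ol F4. CBr4 and PPh3 give (2E)-5-bromo-2-iodopent-2-ene F5. Compound 17 is alkylated with it (NaH, DMF) to the iodoalkenyl phosphonate F6, and a Stille coupling with tributyl(vinyl)stannane (Pd(PPh3)4, DMF, 60 °C) should install the vinyl group with retention to give 18.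

Step 2. Oxidation may occur at the wrong allylic position, run on to the acid or stall at low conversion. The fallback sets out from 2 and comes back at 7; it builds the enal by olefination instead of C–H oxidation. The Grignard reagent of commercial 2-(2-bromoethyl)-1,3-dioxolane is converted with CuBr·SMe2 into its organocopper, added to 2 and iodinated to the Z-iodoalkenyl acetal F7. Aqueous HCl in THF frees the aldehyde F8, and a Wittig reaction with Ph3P=C(Me)CHO (toluene, 90 °C) should give the E-enal 7.

Further compounds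
F1 | step 11 | methyl (2Z,5R,6E)-2-[(3E)-6-hydroxy-4-methylhex-3-en-1-yl]-5-[(3Z)-4-iodo-3-methylbut-3-en-1-yl]-6,10-dimethylundeca-2,6,9-trienoate | COC(=O)/C(CC/C=C(\C)CCO)=C\C[C@@H](CC/C(C)=C\I)/C(C)=C/CC=C(C)C
F2 | step 11 | methyl (2Z,5R,6E)-2-[(3E)-6-iodo-4-methylhex-3-en-1-yl]-5-[(3Z)-4-iodo-3-methylbut-3-en-1-yl]-6,10-dimethylundeca-2,6,9-trienoate | COC(=O)/C(CC/C=C(\C)CCI)=C\C[C@@H](CC/C(C)=C\I)/C(C)=C/CC=C(C)C
F3 | step 11 | alkylzinc iodide of F2 (zinc at the former CH2I carbon) | COC(=O)/C(CC/C=C(\C)CC[Zn]I)=C\C[C@@H](CC/C(C)=C\I)/C(C)=C/CC=C(C)C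
F4 | step 8 | (3E)-4-iodopent-3-en-1-ol | C/C(I)=C\CCO
F5 | step 8 | (2E)-5-bromo-2-iodopent-2-ene | C/C(I)=C\CCBr
F6 | step 8 | methyl (5E)-2-[bis(2,2,2-trifluoroethoxy)phosphoryl]-6-iodohept-5-enoate | COC(=O)C(CC/C=C(\C)I)P(=O)(OCC(F)(F)F)OCC(F)(F)F
F7 | step 2 | 2-[(3Z)-4-iodo-3-methylbut-3-en-1-yl]-1,3-dioxolane | I/C=C(C)\CCC1OCCO1
F8 | step 2 | (4Z)-5-iodo-4-methylpent-4-enal | O=CCC/C(C)=C\I
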